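For a quick number, the hunch that self-condensation is the nucleophile's one drain is the trap: each turn of the electrophile step also sets free an acid, and that acid can take up a further nucleophile.

    2 nucleophile → self-condensation product (k1 = 6550 /M/s)
    target ⇌ isomer of the product (K2 = 0.49, k2 = 0.301 /s)
    acid set free + free base ⇌ salt of the base (K3 = 2.46 × 10⁵ /M, k3 = 6280 /M/s)
    electrophile + nucleophile → acid set free + target (k4 = 1030 /M/s)
    nucleophile + acid set free ⇌ protonated nucleophile, settled at all times (K5 = 7.6 × 10⁶ /M)
    target → over-reaction product (k6 = 0.146 /s)
electrophile 0.50 mM; nucleophile 0.400 mM; free base 0.600 mM; time 2.5 s
* part of the electrophile that has reacted at 2.5 s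
* share of the unused nucleophile that is free and not bound as protonated nucleophile, at 2.5 s
- where a step has two of a species, its rate is k times that concentration squared, and two are used at each turn
- run time (flask): 2.5 s

At the start the equilibrium constant of protonation times the charged nucleophile is 3000, above the 150 of the salt-forming step with the free base as charged, so this reckoning lets each acid set free stand as protonated nucleophile, and each electrophile turn costs two nucleophile. One quantity then serves this reckoning: the crossing concentration, the rate constant of the electrophile step times the electrophile over the rate constant of self-condensation, which is the free nucleophile at which the two drains, two nucleophile per turn each, are equal, 0.0786 mM. Held at constant electrophile, that step is pseudo-first-order in nucleophile, and the rate law integrates to: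

nucleophile left = crossing / [(1 + crossing / nucleophile charged) × exp(2 × electrophile rate constant × electrophile × time) − 1]

electrophile used = 0.5 × crossing × ln[(nucleophile charged + crossing) / (nucleophile left + crossing)]

First round, electrophile as charged: nucleophile left 0.00534 mM, electrophile used 0.0684 mM.

Second round, that answer put back, electrophile at its mean 0.466 mM: crossing 0.0732 mM, nucleophile left 0.00609 mM, electrophile used 0.0654 mM.

So c is 13.1 %, and the free share, nucleophile left over nucleophile left plus electrophile used, is 8.52 %, with the acid taken by the free base not counted.

The forecast gives 13.5 % and 12 %, the second above this reckoning, on the grounds that “nucleophile is rapidly consumed by its fast self-condensation and by binding the released acid”.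

The flask gives 13.3 % and 12.3 %, against the 13.1 % and 8.52 % reckoned, and at 2.50 s it holds 0.0623 mM of protonated nucleophile beside 0.00329 mM of salt of the base. That flask's free nucleophile, 0.00872 mM, then lies below the crossing. In the neighbour flask with 2.0 mM of electrophile the crossing rises to 0.315 mM, and one round of the same lines gives c of 6.45 %. That neighbour flask gives 6.99 %, and it holds 0.0236 mM of salt of the base.

Its constants are made up; no experiment stands behind them.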